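With the side chain numbered C1' (ArOCH2), C2'/C3' (oxirane carbons, methyl on C3'), C4' (CH2), C5' (carbinol) and C6'=C7' (isobutenyl), C1' and C4' sit cis on the oxirane ring, so the epoxide derives from a Z C2'=C3' olefin. The route disconnects that olefin: ring-closing metathesis of an acrylate onto a methallyl group forms C2'=C3' inside a six-membered lactone ring (C1' to C5' plus the C5' oxygen), which can only hold the Z geometry and also delivers C1' and C5' oxygens differentiated. The precursor is the acrylate of (S)-2,6-dimethylhepta-1,5-dien-4-ol, made by asymmetric methallylation of 3-methylbut-2-enal; reduction, reagent-controlled epoxidation and etherification with the coumarin phenol finish the target.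

Key step: step 3

Remark: (−)-B-methoxydiisopinocampheylborane (the enantiomer derived from (+)-α-pinene) and 7-hydroxy-8-methoxycoumarin are taken as purchasable; intermediates 6 to 12 are acid-labile allylic alcohol derivatives, so all work-ups are kept neutral or basic.

Step 1
Reactants: 1 2-methylallylmagnesium chloride; 2 (−)-B-methoxydiisopinocampheylborane; 3 3-methylbut-2-enal
Product: 6 (S)-2,6-dimethylhepta-1,5-dien-4-ol, via B-methallyldiisopinocampheylborane 4 (not isolated), via dienyl diisopinocampheylborinate 5 (not isolated)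
Conditions: 1 + 2, Et2O/THF, −78 °C → rt; then 3, −78 °C; then 3 M NaOH, 30% H2O2, 0 °C → rt
Reagents that add atoms: none
Why: Brown asymmetric allylboration, in which reagent 4 adds 1,2 to the enal through a closed chair six-membered transition state and the isopinocampheyl groups of the (+)-α-pinene series direct the methallyl group to the Si face of the aldehyde, which should set C5' as S before oxidative work-up cleaves borinate 5.

Step 2
Reactants: 6 (S)-2,6-dimethylhepta-1,5-dien-4-ol; 7 acryloyl chloride
Product: 8 (S)-2,6-dimethylhepta-1,5-dien-4-yl acrylate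
Conditions: Et3N, DMAP (cat.), CH2Cl2, −20 → 0 °C
Reagents that add atoms: none
Why: O-acylation of a secondary alcohol by an acid chloride (nucleophilic acyl substitution) under basic conditions, which leaves the acid-labile allylic C5'–O bond and its configuration untouched.

Step 3
Reactants: 8 (S)-2,6-dimethylhepta-1,5-dien-4-yl acrylate
Product: 9 (S)-4-methyl-6-(2-methylprop-1-enyl)-5,6-dihydro-2H-pyran-2-one
Conditions: second-generation Grubbs catalyst (H2IMes)(PCy3)Cl2Ru=CHPh (5 mol %), CH2Cl2 (0.005 M), reflux, Ar sparge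
Reagents that add atoms: none
Why: Olefin metathesis by the Chauvin mechanism: a ruthenium alkylidene formed on the acrylate or on the 1,1-disubstituted C3'=CH2 olefin undergoes intramolecular [2+2] cycloaddition with the other olefin, and cycloreversion of the ruthenacyclobutane releases the C2'=C3' bond and, after turnover, ethylene. The closest known reaction type is the ring-closing metathesis of acrylates of homoallylic and methallyl carbinols to 5,6-dihydropyran-2-ones with N-heterocyclic carbene ruthenium catalysts. The lactone ring (C1' to C5' plus the C5' oxygen) is closed as a six-membered ring whose new olefin is endocyclic, so only the Z geometry, with C1' cis to C4', can form. No stereocentre is created, and the C5' centre takes no part and is retained. The step needs chemoselectivity for the methallyl olefin over the isobutenyl C6'=C7' olefin and cyclisation over dimerisation: the trisubstituted olefin is the least reactive partner and closing onto it would give a strained five-membered butenolide, while high dilution and removal of ethylene favour ring closure.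

Step 4
Reactants: 9 (S)-4-methyl-6-(2-methylprop-1-enyl)-5,6-dihydro-2H-pyran-2-one
Product: 10 (2Z,5S)-3,7-dimethylocta-2,6-diene-1,5-diol
Conditions: iBu2AlH (3.5 equiv), CH2Cl2, −78 → 0 °C; aq. KNaC4H4O6 work-up
Reagents that add atoms: none
Why: 1,2-Hydride reduction of the unsaturated lactone carbonyl to the alcohol level with excess aluminium hydride should open the ring to the primary allylic and secondary alcohols with the Z C2'=C3' geometry retained, and the neutral tartrate work-up avoids acid-induced cyclisation of the diol.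

Step 5
Reactants: 10 (2Z,5S)-3,7-dimethylocta-2,6-diene-1,5-diol
Product: 11 (2Z,5S)-1,5-bis(tert-butyldimethylsilyloxy)-3,7-dimethylocta-2,6-diene
Conditions: TBSCl (2.5 equiv), imidazole, DMF, 0 °C → rt
Reagents that add atoms: tert-butyldimethylsilyl chloride, CC(C)(C)[Si](C)(C)Cl
Why: Imidazole-promoted silyl ether formation on both hydroxyls under mild base, which touches neither the olefins nor the C5' centre.

Step 6
Reactants: 11 (2Z,5S)-1,5-bis(tert-butyldimethylsilyloxy)-3,7-dimethylocta-2,6-diene
Product: 12 (2Z,5S)-5-(tert-butyldimethylsilyloxy)-3,7-dimethylocta-2,6-dien-1-ol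
Conditions: HF·pyridine, pyridine, THF, 0 °C
Reagents that add atoms: none
Why: Selective desilylation, since buffered fluoride should cleave the unhindered primary silyl ether much faster than the secondary one, which is flanked by C4' and the isobutenyl group.

Step 7
Reactants: 12 (2Z,5S)-5-(tert-butyldimethylsilyloxy)-3,7-dimethylocta-2,6-dien-1-ol
Product: 13 [(2S,3R)-3-[(2S)-2-(tert-butyldimethylsilyloxy)-4-methylpent-3-enyl]-3-methyloxiran-2-yl]methanol
Conditions: Ti(OiPr)4 (0.2 equiv), L-(+)-diethyl tartrate (0.25 equiv), tBuOOH (2 equiv, decane), 4 Å MS, CH2Cl2, −20 °C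
Reagents that add atoms: tert-butyl hydroperoxide, CC(C)(C)OO
Why: Sharpless asymmetric epoxidation, in which the titanium tartrate complex binds the primary allylic alcohol and delivers the peroxide oxygen to the olefin face that L-(+)-tartrate selects for allylic alcohols, which on this Z (nerol-type) olefin should set C2' as S and C3' as R with C1' and C4' cis, while the silylated C5' oxygen cannot direct oxidation of the isobutenyl olefin.

Step 8
Reactants: 13 [(2S,3R)-3-[(2S)-2-(tert-butyldimethylsilyloxy)-4-methylpent-3-enyl]-3-methyloxiran-2-yl]methanol; 14 7-hydroxy-8-methoxycoumarin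
Product: 15 7-{[(2S,3R)-3-[(2S)-2-(tert-butyldimethylsilyloxy)-4-methylpent-3-enyl]-3-methyloxiran-2-yl]methoxy}-8-methoxy-2H-chromen-2-one
Conditions: PPh3, iPrO2CN=NCO2iPr (DIAD), THF, 0 °C → rt
Reagents that add atoms: none
Why: Mitsunobu etherification, in which the primary C1' hydroxyl is activated as its oxyphosphonium ion and displaced by the acidic coumarin phenoxide in an SN2 step at a non-stereogenic carbon under neutral conditions that spare the epoxide.

Step 9
Reactants: 15 7-{[(2S,3R)-3-[(2S)-2-(tert-butyldimethylsilyloxy)-4-methylpent-3-enyl]-3-methyloxiran-2-yl]methoxy}-8-methoxy-2H-chromen-2-one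
Product: 16 7-{[(2S,3R)-3-[(2S)-2-hydroxy-4-methylpent-3-enyl]-3-methyloxiran-2-yl]methoxy}-8-methoxy-2H-chromen-2-one (CNP0223665.2)
Conditions: Bu4NF, AcOH (1:1), THF, 0 °C → rt
Reagents that add atoms: none
Why: Fluoride-mediated cleavage of the secondary silyl ether, buffered with acetic acid so that neither the epoxide nor the coumarin lactone meets a free alkoxide.

Compound list

1 | 2-methylallylmagnesium chloride | CC(=C)C[Mg]Cl | starting material
2 | (−)-B-methoxydiisopinocampheylborane, from (+)-α-pinene | COB([C@@H]1C[C@@H]2C[C@H]([C@H]1C)C2(C)C)[C@@H]1C[C@@H]2C[C@H]([C@H]1C)C2(C)C | starting material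
3 | 3-methylbut-2-enal | CC(C)=CC=O | starting material
4 | B-(2-methylallyl)diisopinocampheylborane (B-methallyldiisopinocampheylborane), formed in the flask | CC(=C)CB([C@@H]1C[C@@H]2C[C@H]([C@H]1C)C2(C)C)[C@@H]1C[C@@H]2C[C@H]([C@H]1C)C2(C)C | intermediate
5 | (S)-2,6-dimethylhepta-1,5-dien-4-yl diisopinocampheylborinate, formed in the flask | CC(=C)C[C@H](OB([C@@H]1C[C@@H]2C[C@H]([C@H]1C)C2(C)C)[C@@H]1C[C@@H]2C[C@H]([C@H]1C)C2(C)C)C=C(C)C | intermediate
6 | (S)-2,6-dimethylhepta-1,5-dien-4-ol | CC(=C)C[C@H](O)C=C(C)C | intermediate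
7 | acryloyl chloride | C=CC(=O)Cl | starting material
8 | (S)-2,6-dimethylhepta-1,5-dien-4-yl acrylate | C=CC(=O)O[C@@H](CC(C)=C)C=C(C)C | intermediate
9 | (S)-4-methyl-6-(2-methylprop-1-enyl)-5,6-dihydro-2H-pyran-2-one | CC1=CC(=O)O[C@H](C=C(C)C)C1 | intermediate
10 | (2Z,5S)-3,7-dimethylocta-2,6-diene-1,5-diol | OC/C=C(C)\C[C@H](O)C=C(C)C | intermediate
11 | (2Z,5S)-1,5-bis(tert-butyldimethylsilyloxy)-3,7-dimethylocta-2,6-diene | CC(C)(C)[Si](C)(C)OC/C=C(C)\C[C@H](O[Si](C)(C)C(C)(C)C)C=C(C)C | intermediate
12 | (2Z,5S)-5-(tert-butyldimethylsilyloxy)-3,7-dimethylocta-2,6-dien-1-ol | OC/C=C(C)\C[C@H](O[Si](C)(C)C(C)(C)C)C=C(C)C | intermediate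
13 | [(2S,3R)-3-[(2S)-2-(tert-butyldimethylsilyloxy)-4-methylpent-3-enyl]-3-methyloxiran-2-yl]methanol | OC[C@@H]1O[C@]1(C)C[C@H](O[Si](C)(C)C(C)(C)C)C=C(C)C | intermediate
14 | 7-hydroxy-8-methoxycoumarin | COc1c(O)ccc2ccc(=O)oc12 | starting material
15 | 7-{[(2S,3R)-3-[(2S)-2-(tert-butyldimethylsilyloxy)-4-methylpent-3-enyl]-3-methyloxiran-2-yl]methoxy}-8-methoxy-2H-chromen-2-one | COc1c(OC[C@@H]2O[C@]2(C)C[C@H](O[Si](C)(C)C(C)(C)C)C=C(C)C)ccc2ccc(=O)oc12 | intermediate
16 | 7-{[(2S,3R)-3-[(2S)-2-hydroxy-4-methylpent-3-enyl]-3-methyloxiran-2-yl]methoxy}-8-methoxy-2H-chromen-2-one | COc1c(OC[C@@H]2O[C@]2(C)C[C@H](O)C=C(C)C)ccc2ccc(=O)oc12 | target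

Total step count: 9. Longest linear sequence: 9 steps (3 → 6 → 8 → 9 → 10 → 11 → 12 → 13 → 15 → 16).

Steps most likely to fail

Step 3. Neither the acrylate nor the 1,1-disubstituted olefin loads the catalyst well, so turnover may be slow and catalyst decay, intermolecular cross-metathesis or engagement of the isobutenyl olefin may compete. Fallback, from 3 back to 9: the Z olefin is made by an intramolecular Horner–Wadsworth–Emmons reaction instead. Aldehyde 3 is allylated with (−)-B-allyldiisopinocampheylborane (sold as a pentane solution; the B-allyl analogue of 4 in the same pinene series, hence the same Si-face addition; Et2O, −78 °C, then NaOH, H2O2). Through (S)-6-methylhepta-1,5-dien-4-yl diisopinocampheylborinate F1 (not isolated) this should give (S)-6-methylhepta-1,5-dien-4-ol F2. Esterification with diethylphosphonoacetic acid (DCC, DMAP, CH2Cl2) gives (S)-6-methylhepta-1,5-dien-4-yl 2-(diethoxyphosphoryl)acetate F3. Wacker oxidation (PdCl2, CuCl, O2, DMF/H2O) of the only monosubstituted olefin gives the methyl ketone (S)-6-methyl-2-oxohept-5-en-4-yl 2-(diethoxyphosphoryl)acetate F4. LiCl and iPr2NEt in MeCN (Masamune–Roush conditions) then close the six-membered ring to lactone 9, where the route resumes at step 4.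

Step 7. Facial selectivity may erode on a Z-trisubstituted allylic alcohol, possibly through mismatching with the C5' centre, and epoxidation may be slow. Fallback, from 9 to 16: substrate control in the lactone ring replaces reagent control. Lactone 9 is epoxidised nucleophilically with alkaline H2O2 (NaOH, MeOH, 0 °C, mild acid work-up; Weitz–Scheffer type). The hydroperoxide should add to C3' of the half-chair anti to the pseudo-equatorial isobutenyl group and give the trans epoxy lactone (1R,4S,6R)-6-methyl-4-(2-methylprop-1-enyl)-3,7-dioxabicyclo[4.1.0]heptan-2-one F7, whose oxirane has the 2'R,3'R configuration. NaBH4 (EtOH, 0 °C) reduces it to the epoxy diol (2S)-1-[(2R,3S)-3-(hydroxymethyl)-2-methyloxiran-2-yl]-4-methylpent-3-en-2-ol F8. A Mitsunobu reaction with phenol 14 (PPh3, DIAD, THF, 0 °C) at the primary hydroxyl then gives target 16 directly.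

Step 6. Discrimination between the two allylic silyl ethers may be incomplete (cleavage of both or of neither), and acid may ionise the allylic C–O bonds. Fallback, from 10 back to 12: the hydroxyls are told apart by acylation rather than by differential desilylation. Diol 10 is acetylated at the primary hydroxyl alone (AcCl, 2,4,6-collidine, CH2Cl2, −78 °C) to (2Z,5S)-5-hydroxy-3,7-dimethylocta-2,6-dien-1-yl acetate F5. The secondary hydroxyl is silylated (TBSCl, imidazole, DMF) to (2Z,5S)-5-(tert-butyldimethylsilyloxy)-3,7-dimethylocta-2,6-dien-1-yl acetate F6. Methanolysis (K2CO3, MeOH, 0 °C) returns alcohol 12.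

Further compounds

F1 | step 3 | (S)-6-methylhepta-1,5-dien-4-yl diisopinocampheylborinate | C=CC[C@H](OB([C@@H]1C[C@@H]2C[C@H]([C@H]1C)C2(C)C)[C@@H]1C[C@@H]2C[C@H]([C@H]1C)C2(C)C)C=C(C)C
F2 | step 3 | (S)-6-methylhepta-1,5-dien-4-ol | C=CC[C@H](O)C=C(C)C
F3 | step 3 | (S)-6-methylhepta-1,5-dien-4-yl 2-(diethoxyphosphoryl)acetate | CCOP(=O)(OCC)CC(=O)O[C@@H](CC=C)C=C(C)C
F4 | step 3 | (S)-6-methyl-2-oxohept-5-en-4-yl 2-(diethoxyphosphoryl)acetate | CCOP(=O)(OCC)CC(=O)O[C@@H](CC(C)=O)C=C(C)C
F5 | step 6 | (2Z,5S)-5-hydroxy-3,7-dimethylocta-2,6-dien-1-yl acetate | CC(=O)OC/C=C(C)\C[C@H](O)C=C(C)C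
F6 | step 6 | (2Z,5S)-5-(tert-butyldimethylsilyloxy)-3,7-dimethylocta-2,6-dien-1-yl acetate | CC(=O)OC/C=C(C)\C[C@H](O[Si](C)(C)C(C)(C)C)C=C(C)C
F7 | step 7 | (1R,4S,6R)-6-methyl-4-(2-methylprop-1-enyl)-3,7-dioxabicyclo[4.1.0]heptan-2-one | O=C1[C@@H]2O[C@]2(C)C[C@@H](C=C(C)C)O1
F8 | step 7 | (2S)-1-[(2R,3S)-3-(hydroxymethyl)-2-methyloxiran-2-yl]-4-methylpent-3-en-2-ol | OC[C@@H]1O[C@]1(C)C[C@H](O)C=C(C)C
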